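(The data stem from a simulated flask for an exercise; the scatter is artificial.)

The ratio to watch was Q over the E charged. Each E that starts makes one chain, so this ratio is the average chain length (the number-average degree of polymerisation) if every E has started. The real length is the ratio divided by f, the share of E started. Since f cannot pass one, I called the ratio the floor, F.

| setting | grey | teal | blue | midnight | noon |
|---|---|---|---|---|---|
| D | 20 mM | 20 mM | 40 mM | 20 mM | 20 mM |
| L | 2 mM | 2 mM | 2 mM | 2.00 mM | 2.00 mM |
| E | 33 µM | 50 µM | 66 µM | 66 µM | 66 µM |
| remark | run made earlier | run made earlier | run made earlier |  |  |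
| time |  |  |  | 2.0 d | 8.0 d |

| run | time / h | Q / % |
|---|---|---|
| grey | 8.00 | 1.4 |
| grey | 15.0 | 0.6 |
| grey | 25.0 | 3.1 |
| grey | 30.0 | 4.4 |
| grey | 40.0 | 8.2 |
| grey | 50.0 | 11.2 |
| teal | 8.00 | 1.3 |
| teal | 15.0 | 2.5 |
| teal | 25.0 | 5.1 |
| teal | 30.0 | 6.8 |
| teal | 40.0 | 11.0 |
| teal | 50.0 | 16.1 |
| blue | 4.00 | 0.3 |
| blue | 8.00 | 0.7 |
| blue | 15.0 | 4.7 |
| blue | 25.0 | 13.1 |
| blue | 50.0 | 34.7 |

(standard deviation of a reading: 0.5 percentage points)

- the average divides the monomer in chains by the number of chains begun, living and dead together
- reactions considered so far: D + E -> X + Q; D + X -> Q + X; L + D -> J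
- the earlier runs do not show the number of chains; that part of a forecast is a guess

- which of the two ends with the longer chains by the average number of monomer units in a chain (chains begun, living or dead) ("neither" if they lie within 10%) (midnight / noon / neither)
- average number of monomer units in a chain (chains begun, living or dead) at the end, midnight
- average number of monomer units in a chain (chains begun, living or dead) at the end, noon

I read grey against teal. At 50.0 h, F was 67.9 in grey and 64.4 in teal; at 25.0 h it was 18.8 and 20.4. These pairs agree within the scatter, though teal held 1.52 times grey's E, so at this D and L, F followed time.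

Teal's slope from 40.0 h to 50.0 h was 1.96 times its slope from 15.0 h to 25.0 h, at a midpoint 2.25 times later. Through that scatter, I read X as still being made at a steady pace, with f well short of one.

Scaling teal's F with the square of time, I put the floor of midnight at 2.0 d at 59.4. If L took its whole charge of D, the floor of noon would top out at 273. With steady starts, Q grows as time squared and chains as time, so I expected noon to be longer, and both lengths to stand above their floors.

The forecast also chose noon, with 68 (55 to 88) for midnight and 235 (185 to 270) for noon. Its noon ground was: “With essentially all 66 µM started, that gives about 235.” There we differed, since I held f well below one.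

The simulation gave noon as the longer, with 175 for midnight and 407 for noon.

    D + E → X + Q (k = 0.00858 M⁻¹ min⁻¹)
    D + X → Q + X, rate k2*[X]*[D] (k = 6.68 M⁻¹ min⁻¹)
    L + D → J (k = 0.0848 M⁻¹ min⁻¹)

Midnight kept 66% of its E, so f was 34.2%, and my floor over f gives 174. Noon had the same charge, and its longer time is the reason its chains outran midnight's : the length was 407 in noon and 175 without the difference in time. At its end, noon's Q reached 80.3% while its f reached 59.7%. In the neighbour flask, midnight's charge read at 20 h, Q of 4.47% scales the floor to 13.4, and f of 17.4% gives 77.0, against a simulated 77.8.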